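## Analysis of the target

Compound 35 is a longipinane, a tricyclo[5.4.0.0(2,8)]undecane. A cyclobutane (C4, C5, C11, C10) is shared by ring A (C1–C4, C10, C11, a 3-methylcyclohex-2-enone) and by the seven-membered ring B (C4–C10). It has six stereocentres, 4R,5S,7R,9R,10R,11R. The four on the cyclobutane are locked to each other: ring B must span C5 and C10 on the face away from the enone bridge, so H5 and the C10 methyl both point over that bridge, and only the sense of the whole cage is free. C7 and C9 must be matched to that sense, with O9 trans to the C10 methyl and O7 trans to O9. Sensitive groups are the enone, the strained β-keto cyclobutane (it can reopen under Lewis acids), and two different α,β-unsaturated esters on hindered carbinols, which cannot be carried through amide-base or tin-hydride steps. The hard points are the quaternary C10 next to the C9 carbinol, telling the two hindered hydroxyls apart, and above all C5. C5 is a secondary neopentyl CH between C4 and the gem-dimethyl carbon C6, so the classical enolate alkylation to pinane-type rings (SN2 at C5) is closed, and a free cation there would draw a methyl from C6. The strategy therefore makes C5 electrophilic as a sulfur-stabilised cation, which needs no backside approach and does not rearrange, and lets C11 of a ring A enol derivative attack it.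

## Retrosynthetic reasoning

Ester C–O bonds at O7 and O9. The two unsaturated acyl groups are cut off first, giving 32 and then 28. They would not survive the bases and the radical reduction used earlier, and the orthogonal pair benzoate (O9) and silyl ether (O7) in 27 lets each hindered hydroxyl be acylated in turn with 29 and 33.

C5–H back to C5–S. The hydrogen on C5 of 27 is traced to the phenylthio group of 26. The sulfur is the handle that makes a cation at C5 possible, and its reductive removal can only deliver hydrogen to the one open position of the cage.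

C5–C11, the key cut. Opening the cyclobutane of 26 between C5 and C11 gives the bicyclic silyl dienol ether 24. The other cyclobutane bonds either involve quaternary C10 or still need an electrophilic C5, whereas C11 is the natural α′ nucleophile of the enone already present in the target. Closing this bond last means that ring strain appears only once, after all other stereocentres are in place. The forward reaction has to create a cation at C5 from the thioketal of 24 that neither rearranges nor eliminates before C11 reaches it.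

C5–S bonds, enone and C1 oxidation level. Compound 24 comes from enone 23, and 23 from the saturated thioketal alcohol 20 through ketone 21. The thioketal is traced to ketone 18 at a stage where ring A is saturated and C1 is a protected alcohol. With an enone in ring A, H4 would be vinylogously acidic and a C5 cation would simply end as a conjugated dienyl sulfide, so the enone is installed after the sulfur. The forward steps must ketalise a crowded carbonyl without touching the ring fusion and then unveil the enone under neutral or kinetic conditions.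

C4–C5. Ketone 18 is opened between the fusion carbon C4 and C5 to aldehyde 15 (via 16 and 17). The trisubstituted C3=C4 alkene of 15 is nucleophilic at C4 only, so an intramolecular carbonyl-ene reaction gives the right constitution, and the tether from C10 fixes the cis C4–C10 fusion. The forward step must close a seven-membered ring and leave oxygen on C5.

C8–C9 and the two carbinols. Aldehyde 15 is traced through 14 and 13 to aldol 12, which is cut at C8–C9 into aldehyde 8 and methyl ketone 10. Ketone 10 can enolise only toward its methyl group and 8 cannot enolise at all, so the union is unambiguous. C9 must be set by the reagent, and C7 then follows by an intramolecular 1,3-anti hydride transfer that also tells the two oxygens apart.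

Ring A and C10. Aldehyde 8 goes back through 7 and 6 to the dienyl acid 4 and the benzoic acid 1; the bond cut is C10–CH3. A Birch reductive methylation of 1 gives, in one step, the quaternary carbon carrying C9 as a carboxyl group, a masked C1 ketone, the C3 methyl and the C3=C4 alkene. The racemic acid 3 is resolved to 4 while the acid handle is still on the stereocentre.

## Alternatives that were turned down

Alternative 1: The cut is the C9–C10 bond of ring B, made on a finished cyclobutane–enone core. In the forward step the photocatalyst Ir[dF(CF3)ppy]2(dtbbpy)PF6 would oxidise a carboxylate on C10; loss of CO2 leaves a tertiary cyclobutyl radical that closes ring B by 7-endo addition to the terminal carbon of a vinyl ketone attached to C6, giving A1.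
- For: a radical is the most forgiving way to bond to a quaternary carbon; the configuration at C10 is forced by the cage; no cation is involved, so elimination and rearrangement are not an issue.
- Against: A1 has a ketone at C7 and a bare CH2 at C9. The O9 ester would have to be introduced afterwards at a position β to that ketone and next to C10, with two stereocentres under substrate control only. The ring A enone is a second radical acceptor and a chromophore. The all-substituted cyclobutane acid that the step starts from, the real difficulty, is not addressed.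
- Comparison: it is stronger in the bond-forming event itself. The chosen plan offers a ring B whose two oxygens and their configurations are fixed before any strain is introduced, and uses its key step to make the cyclobutane itself, so only five steps follow it.

Alternative 2: The cuts are the two bonds that tie the enone bridge to the cyclobutane (C3–C4 and C1–C11). In the forward step Pd(OAc)2 with AgOAc, directed by a quinolin-8-yl amide on C10, would alkenylate both cis β-C–H bonds with an isopropenyl halide to give the meso compound A2.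
- For: the four-membered ring is present from the start; the cis relation is dictated by the directing group; two C–C bonds form in one operation with robust divalent-palladium chemistry.
- Against: the substituent on C10 that is cis to the bridge in 35 is the methyl group, so the directing carboxamide itself would have to be reduced to CH3 at a neopentyl quaternary centre, and the ester turned into C9. The twofold coupling uses an alkenyl rather than an aryl partner. Ring A still has to be closed, and all of ring B with C7 and C9 built on the cage.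
- Comparison: it is stronger in the certainty of the cyclobutane stereochemistry. It is weaker in step economy, because most of the molecule and several redox corrections remain after A2; the chosen plan reaches its key step with everything else complete.

Alternative 3: The cut is the C2=C3 bond of the enone, by retro-aldol condensation to a meso cyclobutane with two cis acetyl groups. In the forward step a cinchona-derived primary amine with an acid would convert one enantiotopic acetyl group into an enamine that adds to the other; dehydration gives A3.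
- For: it is catalytic and enantioselective, and fixes the absolute configuration of all four cyclobutane centres in one step from an achiral precursor. This is clearly better than the resolution used here.
- Against: the meso, fully substituted cyclobutane is as hard to make as in Alternative 2. Its acetyl-bearing carbons can epimerise under the enamine conditions to a trans isomer that cannot cyclise. After A3, the ester must become C9, the C8–C9 bond must be made to the vinyl group, and oxygen must be placed on C7, all on a base-sensitive β-keto cyclobutane.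
- Comparison: it wins on absolute stereocontrol. The chosen plan wins on what remains after the key step and on not having to assemble a crowded cyclobutane before the seven-membered ring exists.

Key step: step 18

## Remarks and assumptions

- Locants C1–C11 are those of the longipinane skeleton of 35. The bicyclo[5.4.0]undecanes 16–25 are named as 5,11-secolongipinanes (ring A: C1–C4, C10, C11; ring B: C4–C10).
- The enantiomer of 1-phenylethylamine in step 2 is chosen so that the (R)-acid 4 forms the less soluble salt.
- Centres marked RS (C1 in 6–20, C5 in 16–17, C3 in 17–22) are epimer mixtures; each is erased later (C5 in step 13, C1 in step 15, C3 in step 16).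

## Route

Step 1
Reactants: 1 3-methoxy-5-methylbenzoic acid
Product: 3 rac-3-methoxy-1,5-dimethylcyclohexa-2,5-diene-1-carboxylic acid, via dilithium dienolate 2 (not isolated)
Conditions: Li, NH3(l), THF, −78 °C; MeI, −78 °C; NH4Cl, then cold aq. citric acid to pH 5
Reagents that add atoms: iodomethane, CI
Why: Birch reduction of a benzoic acid stops at the 1,4-dihydro dianion, with the methoxy and methyl groups left on the two remaining double bonds; C-methylation at the ipso carbon (Birch reductive alkylation) creates the quaternary C10, here still racemic.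

Step 2
Reactants: 3 rac-3-methoxy-1,5-dimethylcyclohexa-2,5-diene-1-carboxylic acid
Product: 4 (R)-3-methoxy-1,5-dimethylcyclohexa-2,5-diene-1-carboxylic acid
Conditions: 1-phenylethylamine (0.6 equiv) as the enantiomer that leads to the (R)-acid, EtOAc, two crystallisations of the salt; cold aq. NaH2PO4, Et2O
Reagents that add atoms: none
Why: Classical resolution through diastereomeric ammonium salts; the carboxyl group sits on the stereocentre, the basic medium protects the enol ether, and the amine and the other enantiomer are recoverable.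

Step 3
Reactants: 4 (R)-3-methoxy-1,5-dimethylcyclohexa-2,5-diene-1-carboxylic acid
Product: 6 (1RS,5S)-5-(hydroxymethyl)-3,5-dimethylcyclohex-3-en-1-ol, via keto acid 5 (not isolated)
Conditions: (CO2H)2, THF/H2O, 0 °C → rt; then LiAlH4, THF, 0 °C → rt
Reagents that add atoms: water, O
Why: Mild acid hydrolysis of the methyl enol ether gives the β,γ-unsaturated ketone without moving the C3=C4 double bond into conjugation, and immediate LiAlH4 reduction converts acid and ketone into the diol; the C1 configuration is irrelevant because C1 is reoxidised in step 15.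

Step 4
Reactants: 6 (1RS,5S)-5-(hydroxymethyl)-3,5-dimethylcyclohex-3-en-1-ol
Product: 7 (1RS,5S)-3,5-dimethyl-1-(triethylsilyloxy)-5-[(triethylsilyloxy)methyl]cyclohex-3-ene
Conditions: Et3SiCl (2.5 equiv), imidazole, DMAP (cat.), CH2Cl2, 0 °C → rt
Reagents that add atoms: chlorotriethylsilane, CC[Si](Cl)(CC)CC
Why: Exhaustive silylation; both hydroxyls are capped before C9 is oxidised, so that a free C1 hydroxyl cannot form a lactol with the C9 aldehyde.

Step 5
Reactants: 7 (1RS,5S)-3,5-dimethyl-1-(triethylsilyloxy)-5-[(triethylsilyloxy)methyl]cyclohex-3-ene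
Product: 8 (1S,5RS)-1,3-dimethyl-5-(triethylsilyloxy)cyclohex-2-ene-1-carbaldehyde
Conditions: (COCl)2, DMSO, CH2Cl2, −78 → −40 °C; Et3N, −78 → 0 °C
Reagents that add atoms: none
Why: Under Swern conditions a primary triethylsilyl ether is cleaved and oxidised to the aldehyde in one pot while a secondary one survives, which gives the non-enolisable C9 aldehyde with C1 still protected.

Step 6
Reactants: 9 4-hydroxy-3,3-dimethylbutan-2-one
Product: 10 3,3-dimethyl-4-(triethylsilyloxy)butan-2-one
Conditions: Et3SiCl, imidazole, CH2Cl2, 0 °C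
Reagents that add atoms: chlorotriethylsilane, CC[Si](Cl)(CC)CC
Why: Silylation of a primary alcohol under conditions too mild to trigger retro-aldol loss of formaldehyde; the ketone brings C5–C8 with the gem-dimethyl group already in place.

Step 7
Reactants: 8 (1S,5RS)-1,3-dimethyl-5-(triethylsilyloxy)cyclohex-2-ene-1-carbaldehyde; 10 3,3-dimethyl-4-(triethylsilyloxy)butan-2-one
Product: 12 (5R)-5-[(1S,5RS)-1,3-dimethyl-5-(triethylsilyloxy)cyclohex-2-en-1-yl]-5-hydroxy-2,2-dimethyl-1-(triethylsilyloxy)pentan-3-one, via boron enolate 11 (not isolated)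
Conditions: 10, (−)-Ipc2BCl, Et3N, Et2O, 0 °C; 8, −78 → −20 °C; H2O2, pH 7 buffer, MeOH, 0 °C
Reagents that add atoms: none
Why: Boron aldol reaction: the ketone can enolise only toward its methyl group and the aldehyde not at all, and the isopinocampheyl ligands choose the aldehyde face in a closed transition state (reagent control), which should set C9 as 9R; if the sense of induction proves opposite the (+)-reagent is used, and the minor C9 epimer is a diastereomer that chromatography removes.

Step 8
Reactants: 12 (5R)-5-[(1S,5RS)-1,3-dimethyl-5-(triethylsilyloxy)cyclohex-2-en-1-yl]-5-hydroxy-2,2-dimethyl-1-(triethylsilyloxy)pentan-3-one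
Product: 13 (1R,3R)-1-[(1S,5RS)-1,3-dimethyl-5-(triethylsilyloxy)cyclohex-2-en-1-yl]-3-hydroxy-4,4-dimethyl-5-(triethylsilyloxy)pentyl benzoate
Conditions: PhCHO (5 equiv), SmI2 (0.3 equiv), THF, −10 °C
Reagents that add atoms: benzaldehyde, O=Cc1ccccc1
Why: Evans–Tishchenko reduction: the samarium-bound hemiacetal formed from the C9 alkoxide and benzaldehyde delivers its hydride intramolecularly to C7 through a chair-like bicyclic transition state, which gives the 1,3-anti alcohol (7R) and leaves O9 as its benzoate, so one step sets C7 and tells the two oxygens apart.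

Step 9
Reactants: 13 (1R,3R)-1-[(1S,5RS)-1,3-dimethyl-5-(triethylsilyloxy)cyclohex-2-en-1-yl]-3-hydroxy-4,4-dimethyl-5-(triethylsilyloxy)pentyl benzoate
Product: 14 (1R,3R)-3-(tert-butyldimethylsilyloxy)-1-[(1S,5RS)-1,3-dimethyl-5-(triethylsilyloxy)cyclohex-2-en-1-yl]-4,4-dimethyl-5-(triethylsilyloxy)pentyl benzoate
Conditions: t-BuMe2SiOTf, 2,6-lutidine, CH2Cl2, −78 → 0 °C
Reagents that add atoms: tert-butyldimethylsilyl trifluoromethanesulfonate, CC(C)(C)[Si](C)(C)OS(=O)(=O)C(F)(F)F
Why: The silyl triflate caps the hindered neopentyl C7 hydroxyl at once, before the benzoate can migrate from O9; a silyl ether on O7 is also a poor electron donor, which matters in step 18.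

Step 10
Reactants: 14 (1R,3R)-3-(tert-butyldimethylsilyloxy)-1-[(1S,5RS)-1,3-dimethyl-5-(triethylsilyloxy)cyclohex-2-en-1-yl]-4,4-dimethyl-5-(triethylsilyloxy)pentyl benzoate
Product: 15 (1R,3R)-3-(tert-butyldimethylsilyloxy)-1-[(1S,5RS)-1,3-dimethyl-5-(triethylsilyloxy)cyclohex-2-en-1-yl]-4,4-dimethyl-5-oxopentyl benzoate
Conditions: (COCl)2, DMSO, CH2Cl2, −78 → −40 °C; Et3N, −78 → 0 °C
Reagents that add atoms: none
Why: The same selective Swern cleavage–oxidation as in step 5 converts only the primary triethylsilyl ether into the C5 aldehyde; the secondary silyl ethers and the benzoate are untouched.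

Step 11
Reactants: 15 (1R,3R)-3-(tert-butyldimethylsilyloxy)-1-[(1S,5RS)-1,3-dimethyl-5-(triethylsilyloxy)cyclohex-2-en-1-yl]-4,4-dimethyl-5-oxopentyl benzoate
Product: 16 (1RS,4R,5RS,7R,9R,10S)-9-(benzoyloxy)-7-(tert-butyldimethylsilyloxy)-1-(triethylsilyloxy)-5,11-secolongipin-2-en-5-ol
Conditions: Me2AlCl (2.5 equiv), CH2Cl2, −78 → −20 °C
Reagents that add atoms: none
Why: Lewis-acid carbonyl-ene cyclisation: the activated, non-enolisable aldehyde is attacked by C4, the less substituted carbon of the trisubstituted alkene, and the double bond moves to C2=C3 (an exocyclic isomer would converge in step 12); the chain hangs from C10 and can reach only its own face of C4, which sets the cis C4–C10 fusion (4R), and the quaternary C6 and C10 favour the seven-membered ring.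

Step 12
Reactants: 16 (1RS,4R,5RS,7R,9R,10S)-9-(benzoyloxy)-7-(tert-butyldimethylsilyloxy)-1-(triethylsilyloxy)-5,11-secolongipin-2-en-5-ol
Product: 17 (1RS,3RS,4R,5RS,7R,9R,10S)-9-(benzoyloxy)-7-(tert-butyldimethylsilyloxy)-1-(triethylsilyloxy)-5,11-secolongipinan-5-ol
Conditions: H2 (1 atm), [Ir(cod)(PCy3)(py)]PF6 (5 mol%), CH2Cl2, rt
Reagents that add atoms: none
Why: Hydroxyl-directed homogeneous hydrogenation reduces the hindered alkene without hydrogenolysis of the allylic silyl ether; saturating ring A removes the allylic activation of H4 before sulfur is put on C5.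

Step 13
Reactants: 17 (1RS,3RS,4R,5RS,7R,9R,10S)-9-(benzoyloxy)-7-(tert-butyldimethylsilyloxy)-1-(triethylsilyloxy)-5,11-secolongipinan-5-ol
Product: 18 (1RS,3RS,4R,7R,9R,10S)-9-(benzoyloxy)-7-(tert-butyldimethylsilyloxy)-1-(triethylsilyloxy)-5,11-secolongipinan-5-one
Conditions: Dess–Martin periodinane, NaHCO3, CH2Cl2, rt
Reagents that add atoms: none
Why: Buffered periodinane oxidation of a hindered secondary alcohol; neutral conditions keep the epimerisable H4 next to the new ketone in place.

Step 14
Reactants: 18 (1RS,3RS,4R,7R,9R,10S)-9-(benzoyloxy)-7-(tert-butyldimethylsilyloxy)-1-(triethylsilyloxy)-5,11-secolongipinan-5-one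
Product: 20 (1RS,3RS,4R,7R,9R,10S)-9-(benzoyloxy)-7-(tert-butyldimethylsilyloxy)-5,5-bis(phenylthio)-5,11-secolongipinan-1-ol, via triethylsilyl ether 19 (not isolated)
Conditions: PhSSiMe3 (4 equiv), Me3SiOTf (0.2 equiv), CH2Cl2, −78 → −30 °C; then HF·pyridine, pyridine, THF, 0 °C
Reagents that add atoms: (phenylthio)trimethylsilane, C[Si](C)(C)Sc1ccccc1
Why: Silyl-triflate-catalysed thioketalisation with a silyl sulfide is driven by Si–O bond formation and runs cold and aprotic, so the intermediate cation is captured by sulfur rather than losing H4; ring A has no carbonyl or double bond at this stage, so H4 is not activated. Buffered HF then removes the unhindered secondary triethylsilyl ether and leaves the hindered tert-butyldimethylsilyl ether.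

Step 15
Reactants: 20 (1RS,3RS,4R,7R,9R,10S)-9-(benzoyloxy)-7-(tert-butyldimethylsilyloxy)-5,5-bis(phenylthio)-5,11-secolongipinan-1-ol
Product: 21 (3RS,4R,7R,9R,10S)-9-(benzoyloxy)-7-(tert-butyldimethylsilyloxy)-5,5-bis(phenylthio)-5,11-secolongipinan-1-one
Conditions: Dess–Martin periodinane, pyridine, CH2Cl2, 0 °C → rt
Reagents that add atoms: none
Why: The periodinane oxidises the alcohol and leaves sulfides alone; the pyridine buffer keeps acid away from the crowded thioketal.

Step 16
Reactants: 21 (3RS,4R,7R,9R,10S)-9-(benzoyloxy)-7-(tert-butyldimethylsilyloxy)-5,5-bis(phenylthio)-5,11-secolongipinan-1-one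
Product: 23 (4R,7R,9R,10S)-9-(benzoyloxy)-7-(tert-butyldimethylsilyloxy)-5,5-bis(phenylthio)-5,11-secolongipin-2-en-1-one, via lithium enolate 22 (not isolated)
Conditions: LiN(i-Pr)2 (1.05 equiv), THF, −78 °C; PhS(Cl)=N-t-Bu, −78 °C
Reagents that add atoms: none
Why: Sulfinimidoyl chloride dehydrogenation (Mukaiyama): kinetic deprotonation goes to C2 rather than to C11 next to quaternary C10, the enolate is sulfenylated and the adduct undergoes syn-elimination with H3 at −78 °C; only C2=C3 can form because C10 has no hydrogen, and no excess base is left to touch the product, whose H4 is now vinylogously acidic.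

Step 17
Reactants: 23 (4R,7R,9R,10S)-9-(benzoyloxy)-7-(tert-butyldimethylsilyloxy)-5,5-bis(phenylthio)-5,11-secolongipin-2-en-1-one
Product: 24 (4R,7R,9R,10S)-9-(benzoyloxy)-7-(tert-butyldimethylsilyloxy)-5,5-bis(phenylthio)-1-(trimethylsilyloxy)-5,11-secolongipina-1(11),2-diene
Conditions: LiN(i-Pr)2, Me3SiCl (present from the start), THF, −78 °C; Et3N, pentane
Reagents that add atoms: chlorotrimethylsilane, C[Si](C)(C)Cl
Why: Kinetic deprotonation of an enone takes the α′ hydrogen (C11), as in the isophorone series, and the silyl chloride already present traps the cross-conjugated enolate before it can equilibrate to the extended dienolate, which would expel thiolate from C5.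

Step 18
Reactants: 24 (4R,7R,9R,10S)-9-(benzoyloxy)-7-(tert-butyldimethylsilyloxy)-5,5-bis(phenylthio)-1-(trimethylsilyloxy)-5,11-secolongipina-1(11),2-diene
Product: 26 (4R,5R,7R,9R,10R,11R)-9-(benzoyloxy)-7-(tert-butyldimethylsilyloxy)-5-(phenylthio)longipin-2-en-1-one, via thionium ion 25 (not isolated)
Conditions: Me2S(SMe)BF4 (1.2 equiv), 4 Å MS, CH2Cl2, −78 → −30 °C; Et3N, aq. NaHCO3
Reagents that add atoms: none
Why: Proposed new method: Me2S(SMe)BF4 methylthiolates one thioketal sulfur, PhSSMe leaves, and the phenylthio-stabilised cation 25 at C5 is attacked by C11 of the silyl enol ether, after which fluoride from BF4− takes the silyl group and the C1 ketone appears. The closest known reaction types are the Lewis-acid alkylation of silyl enol ethers with α-chloro sulfides and the sulfonium-triggered cyclisation of dithioacetals onto enol silanes, both known for open-chain products and for five- and six-membered rings but not for a cyclobutane. The ring C4–C5–C11–C10 closes in a 4-exo-trig mode at the thionium carbon with the enol double bond exocyclic to the new ring, the same geometry that the classical enolate alkylation to pinane-type ketones uses with a primary leaving group. C11 becomes a stereocentre and is controlled by the cis C4–C10 fusion: C5 hangs from C4 and can reach C11 only on that face of ring A, so the one-carbon bridge is necessarily cis (11R). C5 becomes a stereocentre and is controlled by ring B: C4, C6 and the new bond to C11 must lie on one side, which leaves the phenylthio group pointing over the enone bridge (5R); no other diastereomer of this cage can exist. The step needs C–C bond formation to beat loss of H4 from the cation, fragmentation toward O7 and sulfenylation of the enol ether; the cation cannot eliminate toward quaternary C6 or rearrange because sulfur carries the charge, the silyl ether on O7 is a poor donor, the 2-silyloxydiene is nucleophilic only at C11, and thioketal sulfur is softer toward the sulfonium salt than the enol ether. Formation of the Si–F and C=O bonds makes the closure irreversible and pays for the ring strain, and the cold amine quench removes BF3 before it can reopen the β-thio ketone.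

Step 19
Reactants: 26 (4R,5R,7R,9R,10R,11R)-9-(benzoyloxy)-7-(tert-butyldimethylsilyloxy)-5-(phenylthio)longipin-2-en-1-one
Product: 27 (4R,5S,7R,9R,10R,11R)-9-(benzoyloxy)-7-(tert-butyldimethylsilyloxy)longipin-2-en-1-one
Conditions: Bu3SnH, AIBN (cat.), benzene, 80 °C
Reagents that add atoms: none
Why: Radical desulfurisation: the stannyl radical cleaves the tertiary C5–S bond and the cyclobutyl radical takes hydrogen at the only open position, over the enone bridge (5S); cyclobutyl radicals do not ring-open at a competitive rate, and the hindered enone is a poor partner for the tin radical.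

Step 20
Reactants: 27 (4R,5S,7R,9R,10R,11R)-9-(benzoyloxy)-7-(tert-butyldimethylsilyloxy)longipin-2-en-1-one
Product: 28 (4R,5S,7R,9R,10R,11R)-7-(tert-butyldimethylsilyloxy)-9-hydroxylongipin-2-en-1-one
Conditions: K2CO3, MeOH, rt → 40 °C
Reagents that add atoms: none
Why: Methanolysis of the benzoate; both α-type carbons of the ketone that carry hydrogen (C4 and C11) are bridgeheads and cannot enolise, so mild base does not threaten the cage, and the silyl ether stays.

Step 21
Reactants: 28 (4R,5S,7R,9R,10R,11R)-7-(tert-butyldimethylsilyloxy)-9-hydroxylongipin-2-en-1-one; 29 (E)-2-methylbut-2-enoic acid (tiglic acid)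
Product: 31 (4R,5S,7R,9R,10R,11R)-7-(tert-butyldimethylsilyloxy)-9-[(E)-2-methylbut-2-enoyloxy]longipin-2-en-1-one, via mixed anhydride 30 (not isolated)
Conditions: 29, 2,4,6-Cl3C6H2COCl, Et3N, THF, rt; then 28, DMAP, toluene, 40 °C
Reagents that add atoms: none
Why: Yamaguchi esterification acylates hindered secondary alcohols through the acylpyridinium ion; the E double bond of the tiglate is the stable isomer and is kept.

Step 22
Reactants: 31 (4R,5S,7R,9R,10R,11R)-7-(tert-butyldimethylsilyloxy)-9-[(E)-2-methylbut-2-enoyloxy]longipin-2-en-1-one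
Product: 32 (4R,5S,7R,9R,10R,11R)-7-hydroxy-9-[(E)-2-methylbut-2-enoyloxy]longipin-2-en-1-one
Conditions: HF·pyridine, THF, 0 °C → rt
Reagents that add atoms: none
Why: Acidic fluoride removes the hindered silyl ether without any alkoxide being formed, so the tiglate cannot migrate from O9 to O7.

Step 23
Reactants: 32 (4R,5S,7R,9R,10R,11R)-7-hydroxy-9-[(E)-2-methylbut-2-enoyloxy]longipin-2-en-1-one; 33 3-methylbut-2-enoic acid
Product: 35 (4R,5S,7R,9R,10R,11R)-7-(3-methylbut-2-enoyloxy)-9-[(E)-2-methylbut-2-enoyloxy]longipin-2-en-1-one, via mixed anhydride 34 (not isolated)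
Conditions: 33, 2,4,6-Cl3C6H2COCl, Et3N, THF, rt; then 32, DMAP, toluene, rt
Reagents that add atoms: none
Why: A second Yamaguchi esterification; the mixed anhydride is less prone than the acid chloride to the vinylketene pathway that would give the deconjugated 3-methylbut-3-enoate.

## Compound list

1 | 3-methoxy-5-methylbenzoic acid | COc1cc(C)cc(c1)C(=O)O | starting material
2 | dilithium (3-methoxy-5-methylcyclohexa-2,5-dien-1-ylidene)methanediolate | COC1=CC(=C([O-])[O-])C=C(C)C1.[Li+].[Li+] | intermediate
3 | rac-3-methoxy-1,5-dimethylcyclohexa-2,5-diene-1-carboxylic acid | OC(=O)C1(C)C=C(OC)CC(C)=C1 | intermediate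
4 | (R)-3-methoxy-1,5-dimethylcyclohexa-2,5-diene-1-carboxylic acid | OC(=O)[C@@]1(C)C=C(OC)CC(C)=C1 | intermediate
5 | (S)-1,3-dimethyl-5-oxocyclohex-2-ene-1-carboxylic acid | OC(=O)[C@@]1(C)CC(=O)CC(C)=C1 | intermediate
6 | (1RS,5S)-5-(hydroxymethyl)-3,5-dimethylcyclohex-3-en-1-ol | OC[C@@]1(C)CC(O)CC(C)=C1 | intermediate
7 | (1RS,5S)-3,5-dimethyl-1-(triethylsilyloxy)-5-[(triethylsilyloxy)methyl]cyclohex-3-ene | CC[Si](CC)(CC)OC[C@@]1(C)CC(O[Si](CC)(CC)CC)CC(C)=C1 | intermediate
8 | (1S,5RS)-1,3-dimethyl-5-(triethylsilyloxy)cyclohex-2-ene-1-carbaldehyde | O=C[C@@]1(C)CC(O[Si](CC)(CC)CC)CC(C)=C1 | intermediate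
9 | 4-hydroxy-3,3-dimethylbutan-2-one | CC(=O)C(C)(C)CO | starting material
10 | 3,3-dimethyl-4-(triethylsilyloxy)butan-2-one | CC(=O)C(C)(C)CO[Si](CC)(CC)CC | intermediate
11 | 3,3-dimethyl-4-(triethylsilyloxy)but-1-en-2-yl diisopinocampheylborinate | C=C(OB([C@@H]1C[C@@H]2C[C@H]([C@H]1C)C2(C)C)[C@@H]3C[C@@H]4C[C@H]([C@H]3C)C4(C)C)C(C)(C)CO[Si](CC)(CC)CC | intermediate
12 | (5R)-5-[(1S,5RS)-1,3-dimethyl-5-(triethylsilyloxy)cyclohex-2-en-1-yl]-5-hydroxy-2,2-dimethyl-1-(triethylsilyloxy)pentan-3-one | CC[Si](CC)(CC)OCC(C)(C)C(=O)C[C@@H](O)[C@@]1(C)CC(O[Si](CC)(CC)CC)CC(C)=C1 | intermediate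
13 | (1R,3R)-1-[(1S,5RS)-1,3-dimethyl-5-(triethylsilyloxy)cyclohex-2-en-1-yl]-3-hydroxy-4,4-dimethyl-5-(triethylsilyloxy)pentyl benzoate | CC[Si](CC)(CC)OCC(C)(C)[C@H](O)C[C@@H](OC(=O)c2ccccc2)[C@@]1(C)CC(O[Si](CC)(CC)CC)CC(C)=C1 | intermediate
14 | (1R,3R)-3-(tert-butyldimethylsilyloxy)-1-[(1S,5RS)-1,3-dimethyl-5-(triethylsilyloxy)cyclohex-2-en-1-yl]-4,4-dimethyl-5-(triethylsilyloxy)pentyl benzoate | CC[Si](CC)(CC)OCC(C)(C)[C@H](O[Si](C)(C)C(C)(C)C)C[C@@H](OC(=O)c2ccccc2)[C@@]1(C)CC(O[Si](CC)(CC)CC)CC(C)=C1 | intermediate
15 | (1R,3R)-3-(tert-butyldimethylsilyloxy)-1-[(1S,5RS)-1,3-dimethyl-5-(triethylsilyloxy)cyclohex-2-en-1-yl]-4,4-dimethyl-5-oxopentyl benzoate | O=CC(C)(C)[C@H](O[Si](C)(C)C(C)(C)C)C[C@@H](OC(=O)c2ccccc2)[C@@]1(C)CC(O[Si](CC)(CC)CC)CC(C)=C1 | intermediate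
16 | (1RS,4R,5RS,7R,9R,10S)-9-(benzoyloxy)-7-(tert-butyldimethylsilyloxy)-1-(triethylsilyloxy)-5,11-secolongipin-2-en-5-ol | O=C(O[C@@H]2C[C@@H](O[Si](C)(C)C(C)(C)C)C(C)(C)C(O)[C@@H]3C(C)=CC(O[Si](CC)(CC)CC)C[C@]23C)c1ccccc1 | intermediate
17 | (1RS,3RS,4R,5RS,7R,9R,10S)-9-(benzoyloxy)-7-(tert-butyldimethylsilyloxy)-1-(triethylsilyloxy)-5,11-secolongipinan-5-ol | O=C(O[C@@H]2C[C@@H](O[Si](C)(C)C(C)(C)C)C(C)(C)C(O)[C@@H]3C(C)CC(O[Si](CC)(CC)CC)C[C@]23C)c1ccccc1 | intermediate
18 | (1RS,3RS,4R,7R,9R,10S)-9-(benzoyloxy)-7-(tert-butyldimethylsilyloxy)-1-(triethylsilyloxy)-5,11-secolongipinan-5-one | O=C(O[C@@H]2C[C@@H](O[Si](C)(C)C(C)(C)C)C(C)(C)C(=O)[C@@H]3C(C)CC(O[Si](CC)(CC)CC)C[C@]23C)c1ccccc1 | intermediate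
19 | (1RS,3RS,4R,7R,9R,10S)-9-(benzoyloxy)-7-(tert-butyldimethylsilyloxy)-5,5-bis(phenylthio)-1-(triethylsilyloxy)-5,11-secolongipinane | O=C(O[C@@H]2C[C@@H](O[Si](C)(C)C(C)(C)C)C(C)(C)C(Sc4ccccc4)(Sc5ccccc5)[C@@H]3C(C)CC(O[Si](CC)(CC)CC)C[C@]23C)c1ccccc1 | intermediate
20 | (1RS,3RS,4R,7R,9R,10S)-9-(benzoyloxy)-7-(tert-butyldimethylsilyloxy)-5,5-bis(phenylthio)-5,11-secolongipinan-1-ol | O=C(O[C@@H]2C[C@@H](O[Si](C)(C)C(C)(C)C)C(C)(C)C(Sc4ccccc4)(Sc5ccccc5)[C@@H]3C(C)CC(O)C[C@]23C)c1ccccc1 | intermediate
21 | (3RS,4R,7R,9R,10S)-9-(benzoyloxy)-7-(tert-butyldimethylsilyloxy)-5,5-bis(phenylthio)-5,11-secolongipinan-1-one | O=C(O[C@@H]2C[C@@H](O[Si](C)(C)C(C)(C)C)C(C)(C)C(Sc4ccccc4)(Sc5ccccc5)[C@@H]3C(C)CC(=O)C[C@]23C)c1ccccc1 | intermediate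
22 | lithium C1–C2 enolate of 21 | O=C(O[C@@H]2C[C@@H](O[Si](C)(C)C(C)(C)C)C(C)(C)C(Sc4ccccc4)(Sc5ccccc5)[C@@H]3C(C)C=C(O[Li])C[C@]23C)c1ccccc1 | intermediate
23 | (4R,7R,9R,10S)-9-(benzoyloxy)-7-(tert-butyldimethylsilyloxy)-5,5-bis(phenylthio)-5,11-secolongipin-2-en-1-one | O=C(O[C@@H]2C[C@@H](O[Si](C)(C)C(C)(C)C)C(C)(C)C(Sc4ccccc4)(Sc5ccccc5)[C@@H]3C(C)=CC(=O)C[C@]23C)c1ccccc1 | intermediate
24 | (4R,7R,9R,10S)-9-(benzoyloxy)-7-(tert-butyldimethylsilyloxy)-5,5-bis(phenylthio)-1-(trimethylsilyloxy)-5,11-secolongipina-1(11),2-diene | O=C(O[C@@H]2C[C@@H](O[Si](C)(C)C(C)(C)C)C(C)(C)C(Sc4ccccc4)(Sc5ccccc5)[C@@H]3C(C)=CC(O[Si](C)(C)C)=C[C@]23C)c1ccccc1 | intermediate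
25 | C5 phenylthionium tetrafluoroborate derived from 24 | O=C(O[C@@H]2C[C@@H](O[Si](C)(C)C(C)(C)C)C(C)(C)C(=[S+]c4ccccc4)[C@@H]3C(C)=CC(O[Si](C)(C)C)=C[C@]23C)c1ccccc1.F[B-](F)(F)F | intermediate
26 | (4R,5R,7R,9R,10R,11R)-9-(benzoyloxy)-7-(tert-butyldimethylsilyloxy)-5-(phenylthio)longipin-2-en-1-one | O=C(O[C@@H]2C[C@@H](O[Si](C)(C)C(C)(C)C)C(C)(C)[C@]3(Sc4ccccc4)[C@H]4C(=O)C=C(C)[C@@H]3[C@]42C)c1ccccc1 | intermediate
27 | (4R,5S,7R,9R,10R,11R)-9-(benzoyloxy)-7-(tert-butyldimethylsilyloxy)longipin-2-en-1-one | O=C(O[C@@H]2C[C@@H](O[Si](C)(C)C(C)(C)C)C(C)(C)[C@@H]3[C@H]4C(=O)C=C(C)[C@@H]3[C@]42C)c1ccccc1 | intermediate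
28 | (4R,5S,7R,9R,10R,11R)-7-(tert-butyldimethylsilyloxy)-9-hydroxylongipin-2-en-1-one | O[C@@H]1C[C@@H](O[Si](C)(C)C(C)(C)C)C(C)(C)[C@@H]2[C@H]3C(=O)C=C(C)[C@@H]2[C@]31C | intermediate
29 | (E)-2-methylbut-2-enoic acid (tiglic acid) | C/C=C(\C)C(=O)O | starting material
30 | (E)-2-methylbut-2-enoic 2,4,6-trichlorobenzoic anhydride | C/C=C(\C)C(=O)OC(=O)c1c(Cl)cc(Cl)cc1Cl | intermediate
31 | (4R,5S,7R,9R,10R,11R)-7-(tert-butyldimethylsilyloxy)-9-[(E)-2-methylbut-2-enoyloxy]longipin-2-en-1-one | C/C=C(\C)C(=O)O[C@@H]1C[C@@H](O[Si](C)(C)C(C)(C)C)C(C)(C)[C@@H]2[C@H]3C(=O)C=C(C)[C@@H]2[C@]31C | intermediate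
32 | (4R,5S,7R,9R,10R,11R)-7-hydroxy-9-[(E)-2-methylbut-2-enoyloxy]longipin-2-en-1-one | C/C=C(\C)C(=O)O[C@@H]1C[C@@H](O)C(C)(C)[C@@H]2[C@H]3C(=O)C=C(C)[C@@H]2[C@]31C | intermediate
33 | 3-methylbut-2-enoic acid | CC(C)=CC(=O)O | starting material
34 | 3-methylbut-2-enoic 2,4,6-trichlorobenzoic anhydride | CC(C)=CC(=O)OC(=O)c1c(Cl)cc(Cl)cc1Cl | intermediate
35 | (4R,5S,7R,9R,10R,11R)-7-(3-methylbut-2-enoyloxy)-9-[(E)-2-methylbut-2-enoyloxy]longipin-2-en-1-one | C/C=C(\C)C(=O)O[C@@H]1C[C@@H](OC(=O)C=C(C)C)C(C)(C)[C@@H]2[C@H]3C(=O)C=C(C)[C@@H]2[C@]31C | target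

## Step count and least certain steps

Total: 23 steps. Longest linear sequence: 22 steps (1 to 35 through steps 1–5 and 7–23; step 6 prepares ketone 10).

Step 18 (key step, new method). The most likely failure is that the C5 cation is consumed before the strained ring can close: by loss of H4 to a conjugated trienyl sulfide, by fragmentation toward O7, or because the sulfonium salt sulfenylates the enol ether instead of the thioketal. The closure forms a four-membered ring from a stabilised, hindered cation, and BF3 set free in the step could also reopen the product. Fallback, by the Pummerer reaction, which generates the same cation from a sulfoxide under amine-buffered, fluoride-free conditions and without an external sulfenylating agent: from 23, Bu3SnH (1.1 equiv) and AIBN in benzene at 80 °C remove one phenylthio group to give the mono(phenylthio) enone F1; mCPBA in CH2Cl2 at −78 °C gives the sulfoxide F2; LiN(i-Pr)2 with Me3SiCl as in step 17 gives the sulfinyl silyl dienol ether F3; Me3SiOTf and i-Pr2NEt in CH2Cl2 at −78 °C then trigger the Pummerer ionisation and ring closure, and the route is rejoined at 26.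

Step 14. The most likely failure is incomplete thioketalisation at a carbonyl flanked by a quaternary and a tertiary carbon, together with reversible loss of H4 from the intermediate cation, which would epimerise the ring fusion. Fallback, delivering the second sulfur intramolecularly: from 18, benzene-1,2-dithiol and BF3·OEt2 in CH2Cl2 at −20 °C (the triethylsilyl ether is lost under these conditions) give the spiro-1,3-benzodithiole alcohol F4. The conditions of steps 15–17 then give the ketone F5, the enone F6 and the silyl dienol ether F7. Me2S(SMe)BF4 opens the benzodithiole to an arylthionium ion that closes to the 5-[2-(methyldisulfanyl)phenylthio] ketone F8, and excess Bu3SnH with AIBN removes the whole sulfur substituent, rejoining the route at 27.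

Step 11. The most likely failure is a slow seven-membered ring closure, which lets intermolecular ene or Prins reactions and chloride capture of the C3 cation compete. Fallback, using the γ-carbon of a conjugated enone as the nucleophile: from 15, HF·pyridine (THF, 0 °C) frees the C1 hydroxyl to give the hydroxy aldehyde F9; Dess–Martin periodinane followed by DBU gives the conjugated enone aldehyde F10; Me3SiOTf and Et3N (CH2Cl2, −78 → 0 °C) form the extended silyl dienol ether under equilibrating conditions, and its C4 adds to the aldehyde in an intramolecular vinylogous Mukaiyama aldol reaction to give, after acidic work-up, the hydroxy enone F11. Luche reduction (NaBH4, CeCl3·7H2O, MeOH) gives the diol F12, and selective silylation of the unhindered allylic C1 hydroxyl (Et3SiCl, imidazole) returns to 16.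

Step 7. The most likely failure is poor facial selectivity, because the α-quaternary aldehyde has no bias of its own and chiral boron enolates of methyl ketones are only moderately selective. Fallback, moving the chirality to a Lewis-acid catalyst: from 10, Me3SiOTf and Et3N give the silyl enol ether F13, which is added to 8 in a Mukaiyama aldol reaction under a tartrate-derived acyloxyborane (or (R)-BINOL/Ti(Oi-Pr)4); acidic work-up returns to 12, and any C9 epimer is still a separable diastereomer.

## Further compounds

F1 | step 18 | (4R,5RS,7R,9R,10S)-9-(benzoyloxy)-7-(tert-butyldimethylsilyloxy)-5-(phenylthio)-5,11-secolongipin-2-en-1-one | O=C(O[C@@H]2C[C@@H](O[Si](C)(C)C(C)(C)C)C(C)(C)C(Sc4ccccc4)[C@@H]3C(C)=CC(=O)C[C@]23C)c1ccccc1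
F2 | step 18 | (4R,5RS,7R,9R,10S)-9-(benzoyloxy)-7-(tert-butyldimethylsilyloxy)-5-(phenylsulfinyl)-5,11-secolongipin-2-en-1-one | O=C(O[C@@H]2C[C@@H](O[Si](C)(C)C(C)(C)C)C(C)(C)C(S(=O)c4ccccc4)[C@@H]3C(C)=CC(=O)C[C@]23C)c1ccccc1
F3 | step 18 | (4R,5RS,7R,9R,10S)-9-(benzoyloxy)-7-(tert-butyldimethylsilyloxy)-5-(phenylsulfinyl)-1-(trimethylsilyloxy)-5,11-secolongipina-1(11),2-diene | O=C(O[C@@H]2C[C@@H](O[Si](C)(C)C(C)(C)C)C(C)(C)C(S(=O)c4ccccc4)[C@@H]3C(C)=CC(O[Si](C)(C)C)=C[C@]23C)c1ccccc1
F4 | step 14 | spiro-1,3-benzodithiole at C5 of (1RS,3RS,4R,7R,9R,10S)-9-(benzoyloxy)-7-(tert-butyldimethylsilyloxy)-5,11-secolongipinan-1-ol | O=C(O[C@@H]2C[C@@H](O[Si](C)(C)C(C)(C)C)C(C)(C)C4(Sc5ccccc5S4)[C@@H]3C(C)CC(O)C[C@]23C)c1ccccc1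
F5 | step 14 | spiro-1,3-benzodithiole at C5 of (3RS,4R,7R,9R,10S)-9-(benzoyloxy)-7-(tert-butyldimethylsilyloxy)-5,11-secolongipinan-1-one | O=C(O[C@@H]2C[C@@H](O[Si](C)(C)C(C)(C)C)C(C)(C)C4(Sc5ccccc5S4)[C@@H]3C(C)CC(=O)C[C@]23C)c1ccccc1
F6 | step 14 | spiro-1,3-benzodithiole at C5 of (4R,7R,9R,10S)-9-(benzoyloxy)-7-(tert-butyldimethylsilyloxy)-5,11-secolongipin-2-en-1-one | O=C(O[C@@H]2C[C@@H](O[Si](C)(C)C(C)(C)C)C(C)(C)C4(Sc5ccccc5S4)[C@@H]3C(C)=CC(=O)C[C@]23C)c1ccccc1
F7 | step 14 | spiro-1,3-benzodithiole at C5 of (4R,7R,9R,10S)-9-(benzoyloxy)-7-(tert-butyldimethylsilyloxy)-1-(trimethylsilyloxy)-5,11-secolongipina-1(11),2-diene | O=C(O[C@@H]2C[C@@H](O[Si](C)(C)C(C)(C)C)C(C)(C)C4(Sc5ccccc5S4)[C@@H]3C(C)=CC(O[Si](C)(C)C)=C[C@]23C)c1ccccc1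
F8 | step 14 | (4R,5R,7R,9R,10R,11R)-9-(benzoyloxy)-7-(tert-butyldimethylsilyloxy)-5-[2-(methyldisulfanyl)phenylthio]longipin-2-en-1-one | O=C(O[C@@H]2C[C@@H](O[Si](C)(C)C(C)(C)C)C(C)(C)[C@]3(Sc4ccccc4SSC)[C@H]4C(=O)C=C(C)[C@@H]3[C@]42C)c1ccccc1
F9 | step 11 | (1R,3R)-3-(tert-butyldimethylsilyloxy)-1-[(1S,5RS)-5-hydroxy-1,3-dimethylcyclohex-2-en-1-yl]-4,4-dimethyl-5-oxopentyl benzoate | O=CC(C)(C)[C@H](O[Si](C)(C)C(C)(C)C)C[C@@H](OC(=O)c2ccccc2)[C@@]1(C)CC(O)CC(C)=C1
F10 | step 11 | (1R,3R)-3-(tert-butyldimethylsilyloxy)-1-[(1R)-1,3-dimethyl-5-oxocyclohex-3-en-1-yl]-4,4-dimethyl-5-oxopentyl benzoate | O=CC(C)(C)[C@H](O[Si](C)(C)C(C)(C)C)C[C@@H](OC(=O)c2ccccc2)[C@@]1(C)CC(=O)C=C(C)C1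
F11 | step 11 | (4R,5RS,7R,9R,10S)-9-(benzoyloxy)-7-(tert-butyldimethylsilyloxy)-5-hydroxy-5,11-secolongipin-2-en-1-one | O=C(O[C@@H]2C[C@@H](O[Si](C)(C)C(C)(C)C)C(C)(C)C(O)[C@@H]3C(C)=CC(=O)C[C@]23C)c1ccccc1
F12 | step 11 | (1RS,4R,5RS,7R,9R,10S)-9-(benzoyloxy)-7-(tert-butyldimethylsilyloxy)-5,11-secolongipin-2-ene-1,5-diol | O=C(O[C@@H]2C[C@@H](O[Si](C)(C)C(C)(C)C)C(C)(C)C(O)[C@@H]3C(C)=CC(O)C[C@]23C)c1ccccc1
F13 | step 7 | 3,3-dimethyl-4-(triethylsilyloxy)-2-(trimethylsilyloxy)but-1-ene | C=C(O[Si](C)(C)C)C(C)(C)CO[Si](CC)(CC)CC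
A1 | alternative 1 | longipin-2-ene-1,7-dione (cage configured as in 35) | C1CC(=O)C(C)(C)[C@@H]2[C@H]3C(=O)C=C(C)[C@@H]2[C@]31C
A2 | alternative 2 | methyl 3-[2-(2-methyl-1,3-dioxolan-2-yl)propan-2-yl]-2,4-di(prop-1-en-2-yl)-1-(quinolin-8-ylcarbamoyl)cyclobutane-1-carboxylate (meso) | COC(=O)[C@]1(C(=O)Nc2cccc3cccnc23)[C@@H](C(C)=C)[C@H](C(C)(C)C2(C)OCCO2)[C@H]1C(C)=C
A3 | alternative 3 | methyl 4,6-dimethyl-7-(2-methylbut-3-en-2-yl)-2-oxobicyclo[3.1.1]hept-3-ene-6-carboxylate | C=CC(C)(C)[C@@H]1[C@H]2C(=O)C=C(C)[C@@H]1[C@@]2(C)C(=O)OC
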